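**Strategy.** Numbering: spiro C5; cyclohexene C10(C14)=C1–C2–C3–C4(C15)–C5; cyclopentane C5–C6–C7–C8–C9; lactone C7–C11(=C13)–C12–O–C8. Everything rests on cutting C11 from C7. Because the lactone carbon C11 sits on C7 beside the oxygen-bearing C8, an ester carbene tethered to the C8 oxygen of a C6=C7 cyclopentenol must reach C7 on the oxygen's face. One Rh2(OAc)4-catalysed carbene transfer therefore closes the γ-lactone and a C6–C7–C11 cyclopropane and fixes C7 from C8; reductive cleavage of C11–C6 then leaves the cis-lactone. The precursor is the C8 diazoacetate of a spiro[4.5]decadiene (C6=C7, C10=C1) carrying C3–OTBS and C4–CH3, built from (R)-carvone.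

Key step: step 13

Remark: all locants are those of the first paragraph; C2 and C14 are oxidised only after the lactone exists, because neither an enone nor an allylic ester would survive the electron-transfer step 14.

Step 1
Reactants: 1 (R)-carvone
Product: 2 (5R,6S)-6-methylcarvone
Conditions: LDA, THF, −78 °C; MeI, −78 → 0 °C
Reagents that add atoms: iodomethane, CI
Why: Kinetic α′-enolate methylation of the enone in which iodomethane enters anti to the neighbouring isopropenyl group, giving the trans 5,6-relationship (also the thermodynamic one) that becomes the C3/C4 relationship of the target.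

Step 2
Reactants: 2 (5R,6S)-6-methylcarvone
Product: 4 (5R,6S)-5-acetoxy-2,6-dimethylcyclohex-2-en-1-one, via methoxy hydroperoxide 3 (not isolated)
Conditions: O3, CH2Cl2/MeOH, −78 °C; then Ac2O, Et3N, DMAP (cat.), −10 °C → rt
Reagents that add atoms: ozone, [O-][O+]=O; methanol, CO
Why: Ozone cleaves only the electron-rich isopropenyl alkene and methanol traps the carbonyl oxide as hydroperoxide 3, whose peracetate undergoes Criegee rearrangement with migration of the ring carbon to oxygen with retention, so the C–C bond at C3 becomes a C–O bond of unchanged configuration.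

Step 3
Reactants: 4 (5R,6S)-5-acetoxy-2,6-dimethylcyclohex-2-en-1-one
Product: 5 (1R,2R)-2,4-dimethyl-3-methylidenecyclohex-4-en-1-yl acetate
Conditions: Zn, CH2Br2, TiCl4, THF/CH2Cl2, 0 °C → rt
Reagents that add atoms: dibromomethane, BrCBr
Why: Takai–Lombardo methylenation, in which the non-basic zinc/titanium methylene reagent converts the hindered enone carbonyl into the exocyclic alkene without enolisation, so the C4 methyl centre is not epimerised and the β-acetoxy group is not eliminated.

Step 4
Reactants: 5 (1R,2R)-2,4-dimethyl-3-methylidenecyclohex-4-en-1-yl acetate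
Product: 6 (1R,2R)-2,4-dimethyl-3-methylidenecyclohex-4-en-1-ol
Conditions: K2CO3, MeOH, 0 °C → rt
Reagents that add atoms: none
Why: Base-catalysed methanolysis of a secondary acetate, carried out after the ketone has become the diene so that neither β-elimination nor retro-aldol cleavage is possible.

Step 5
Reactants: 6 (1R,2R)-2,4-dimethyl-3-methylidenecyclohex-4-en-1-ol
Product: 7 TBS ether of dienol 6
Conditions: TBSCl, imidazole, DMF, rt
Reagents that add atoms: tert-butyldimethylsilyl chloride, CC(C)(C)[Si](C)(C)Cl
Why: Standard imidazole-promoted silylation of a secondary alcohol, giving an ether that should tolerate every step up to the final fluoride treatment.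

Step 6
Reactants: 7 TBS ether of dienol 6; 8 trichloroacetyl chloride
Product: 10 spiro dichlorocyclobutanone, via dichloroketene 9 (not isolated)
Conditions: Zn–Cu couple, POCl3, Et2O, rt, slow addition of 8
Reagents that add atoms: none
Why: Zinc dechlorination of 8 releases dichloroketene, which undergoes thermal ketene–alkene [2+2] cycloaddition with the exocyclic alkene of the diene, its carbonyl carbon bonding to the terminal C6 and its CCl2 carbon (the future C9) to C5 where the developing charge is allylic; C5 is set by approach of the CCl2 carbon to the face opposite the adjacent C4 methyl, which is the face of the C3 oxygen, while POCl3 scavenges ZnCl2.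

Step 7
Reactants: 10 spiro dichlorocyclobutanone
Product: 11 spiro dichlorocyclopentanone
Conditions: CH2N2, Et2O/MeOH, 0 °C
Reagents that add atoms: diazomethane, C=[N+]=[N-]
Why: Diazomethane ring expansion (Tiffeneau–Demjanov type) of the strained, chlorine-activated cyclobutanone, in which the unsubstituted CH2 (C6) migrates in preference to the CCl2 carbon, so the new carbon C7 enters between C6 and C8 and C5 is untouched.

Step 8
Reactants: 11 spiro dichlorocyclopentanone
Product: 12 spiro cyclopentanone
Conditions: Zn, NH4Cl, MeOH, rt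
Reagents that add atoms: none
Why: Reductive dehalogenation of an α-halo ketone, in which zinc reduces both C–Cl bonds through zinc enolates that are protonated in methanol, leaving C9 as CH2.

Step 9
Reactants: 12 spiro cyclopentanone
Product: 14 spiro cyclopentenone, via silyl enol ether 13 (not isolated)
Conditions: LDA, TMSCl, THF, −78 °C; then Pd(OAc)2, MeCN, rt
Reagents that add atoms: none
Why: Saegusa–Ito oxidation, in which kinetic deprotonation occurs at the unhindered C7 and not at the neopentyl C9, and in any case only a palladium enolate at C7 has a β-hydrogen (on C6) to eliminate because C5 is quaternary, so the enone can only be C6=C7–C8=O.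

Step 10
Reactants: 14 spiro cyclopentenone
Product: 15 spiro cyclopentenol (8R)
Conditions: (S)-2-methyl-CBS-oxazaborolidine (0.2 equiv), catecholborane, toluene, −78 °C; aq. NaOH work-up
Reagents that add atoms: none
Why: Corey–Bakshi–Shibata reduction, in which the oxazaborolidine binds the carbonyl with the alkenyl arm (C7) as the large and the C9 methylene as the small group and delivers hydride 1,2 to one carbonyl face, so that C8 is set by the catalyst and is expected to be R with the (S)-catalyst.

Step 11
Reactants: 15 spiro cyclopentenol (8R); 16 bromoacetyl bromide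
Product: 17 C8 bromoacetate
Conditions: NaHCO3, MeCN, 0 °C
Reagents that add atoms: none
Why: O-Acylation of the secondary allylic alcohol by the acid bromide under bicarbonate buffering, which leaves the C8–O bond and hence the C8 configuration untouched.

Step 12
Reactants: 17 C8 bromoacetate
Product: 18 C8 diazoacetate
Conditions: TsNHNHTs, DBU, THF, 0 °C
Reagents that add atoms: N,N′-ditosylhydrazine, Cc1ccc(cc1)S(=O)(=O)NNS(=O)(=O)c1ccc(C)cc1
Why: N-Alkylation of N,N′-ditosylhydrazine by the bromoacetate followed by DBU-induced loss of two sulfinate ions converts the CH2Br group into the diazo carbon under conditions mild enough for the allylic ester.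

Step 13
Reactants: 18 C8 diazoacetate
Product: 19 cyclopropane-fused spiro lactone
Conditions: Rh2(OAc)4 (1 mol %), CH2Cl2, reflux, slow addition of 18 (syringe pump), high dilution
Reagents that add atoms: none
Why: Rh2(OAc)4 expels N2 from 18 to give an electrophilic rhodium carbenoid at C11, which adds to C6=C7 in a concerted but asynchronous [2+1] fashion, C11–C7 forming ahead of C11–C6. The closest known reaction type is the dirhodium-catalysed intramolecular cyclopropanation of secondary cycloalk-2-enyl diazoacetates. The γ-lactone (O–C12–C11–C7–C8) closes in the 5-exo mode onto C7, and the cyclopropane (C6–C7–C11) closes as the three-membered ring of the same carbene transfer. C7 and C6 are set by C8, because the three-atom O–C12–C11 tether can reach only the alkene face that carries the C8 oxygen, and C11 is fixed by the cis fusion that this tether enforces (carbonyl inside the lactone, hydrogen outside). The step needs chemoselectivity for C6=C7 over the C10=C1 alkene, over C–H insertion and over carbene dimerisation; the first two are secured by ring size (C10=C1 could be reached only through a seven-membered ring, and the C9 hydrogens are neopentyl), the last by slow addition at high dilution.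

Step 14
Reactants: 19 cyclopropane-fused spiro lactone
Product: 20 cis-fused γ-lactone
Conditions: SmI2 (3 equiv), HMPA, t-BuOH, THF, 0 °C → rt
Reagents that add atoms: none
Why: HMPA-activated SmI2 transfers an electron to the strained lactone carbonyl and the ketyl radical anion fragments (reductive cleavage of an α-cyclopropyl carbonyl compound) at C11–C6, the bond that lies outside the lactone ring and overlaps with the carbonyl π system, whereas the ring-fusion bond C11–C7 is nearly orthogonal to it; a second electron and tert-butanol then deliver hydrogen to C6 and C11, leaving C7 and C8 as the cis-fused lactone.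

Step 15
Reactants: 20 cis-fused γ-lactone
Product: 21 C2 enone
Conditions: CrO3, 3,5-dimethylpyrazole, CH2Cl2, −20 °C
Reagents that add atoms: chromium trioxide, O=[Cr](=O)=O
Why: Allylic oxidation with the CrO3–3,5-dimethylpyrazole complex attacks C2, the only ring allylic methylene (C5 is quaternary, and a methylene is oxidised faster than the C14 methyl), and gives the conjugated enone C10=C1–C2=O directly.

Step 16
Reactants: 21 C2 enone
Product: 22 C2 allylic alcohol (2S)
Conditions: NaBH4, CeCl3·7H2O, MeOH, −78 °C
Reagents that add atoms: none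
Why: Luche reduction gives clean 1,2-reduction of the enone, with hydride expected to add axially to the half-chair in which the C3 silyloxy and C4 methyl groups are equatorial, which places the new C2 hydroxyl equatorial and trans to the C3 oxygen (2S), while the lactone is inert at −78 °C.

Step 17
Reactants: 22 C2 allylic alcohol (2S)
Product: 23 C2/C3 bis(TBS) ether
Conditions: TBSOTf, 2,6-lutidine, CH2Cl2, −40 → 0 °C
Reagents that add atoms: tert-butyldimethylsilyl triflate, CC(C)(C)[Si](C)(C)OS(=O)(=O)C(F)(F)F
Why: A silyl triflate with a hindered pyridine base silylates the hindered secondary allylic alcohol, so that only the C14 hydroxyl made later will be free for esterification.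

Step 18
Reactants: 23 C2/C3 bis(TBS) ether
Product: 26 α-methylene lactone, via Mannich base 24 (not isolated), via methiodide 25 (not isolated)
Conditions: LDA, THF, −78 °C; CH2=NMe2+ I−, −78 °C → rt; then MeI, MeOH, rt; then aq. NaHCO3, CH2Cl2, rt
Reagents that add atoms: Eschenmoser's salt (N,N-dimethylmethyleneiminium iodide), C=[N+](C)C.[I-]
Why: The lactone enolate (C11 is the only acidic position) undergoes a Mannich reaction with the iminium salt, and quaternisation followed by mild base induces β-elimination of trimethylamine to give the exocyclic C11=C13 alkene; C7 is not enolisable, so the cis fusion is retained.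

Step 19
Reactants: 26 α-methylene lactone
Product: 27 C14 allylic alcohol
Conditions: SeO2 (0.5 equiv), t-BuOOH, CH2Cl2, rt
Reagents that add atoms: tert-butyl hydroperoxide, CC(C)(C)OO
Why: SeO2-mediated allylic hydroxylation (Riley oxidation, run with tert-butyl hydroperoxide as terminal oxidant), in which the ene reaction places selenium on the less substituted C1 and takes hydrogen from C14, the only C–H-bearing group on the more substituted alkene carbon C10, and the [2,3]-sigmatropic shift returns C10=C1 with oxygen on C14; the electron-poor C11=C13 alkene does not react, as known for methyl hydroxylation of sesquiterpene α-methylene lactones.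

Step 20
Reactants: 27 C14 allylic alcohol; 28 angelic acid
Product: 30 C14 angelate bis(TBS) ether, via mixed anhydride 29 (not isolated)
Conditions: 28, 2,4,6-trichlorobenzoyl chloride, Et3N, toluene, rt; then 27, toluene, 60 °C
Reagents that add atoms: none
Why: Yamaguchi-type esterification through mixed anhydride 29, which the primary allylic alcohol attacks at the less hindered angeloyl carbonyl; omission of a nucleophilic acyl-transfer catalyst avoids addition–elimination at the double bond, so the Z (angelate) geometry is kept.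

Step 21
Reactants: 30 C14 angelate bis(TBS) ether
Product: 31 CNP0224912.1 (target)
Conditions: HF·pyridine, pyridine/THF, 0 °C → rt
Reagents that add atoms: none
Why: Fluoride-mediated cleavage of both silyl ethers under buffered, non-basic conditions, which should leave the angelate geometry, the allylic ester and the α-methylene lactone untouched.

**Compound list**

1 | (R)-carvone | CC1=CC[C@@H](C(C)=C)CC1=O | starting material
2 | (5R,6S)-6-methylcarvone (methyl trans to isopropenyl) | CC1=CC[C@@H](C(C)=C)[C@H](C)C1=O | intermediate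
3 | methoxy hydroperoxide: (5R,6S)-5-(1-hydroperoxy-1-methoxyethyl)-2,6-dimethylcyclohex-2-en-1-one (side-chain carbon unassigned) | CC1=CC[C@@H](C(C)(OC)OO)[C@H](C)C1=O | intermediate
4 | (5R,6S)-5-acetoxy-2,6-dimethylcyclohex-2-en-1-one | CC1=CC[C@@H](OC(C)=O)[C@H](C)C1=O | intermediate
5 | (1R,2R)-2,4-dimethyl-3-methylidenecyclohex-4-en-1-yl acetate | CC1=CC[C@@H](OC(C)=O)[C@H](C)C1=C | intermediate
6 | (1R,2R)-2,4-dimethyl-3-methylidenecyclohex-4-en-1-ol | CC1=CC[C@@H](O)[C@H](C)C1=C | intermediate
7 | TBS ether of 6: tert-butyl{[(1R,2R)-2,4-dimethyl-3-methylidenecyclohex-4-en-1-yl]oxy}dimethylsilane | CC1=CC[C@@H](O[Si](C)(C)C(C)(C)C)[C@H](C)C1=C | intermediate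
8 | trichloroacetyl chloride | ClC(Cl)(Cl)C(Cl)=O | starting material
9 | dichloroketene | ClC(Cl)=C=O | intermediate
10 | spiro dichlorocyclobutanone: ring C5–C9Cl2–C8(=O)–C6H2 spiro at C5 to cyclohexene C10(CH3)=C1H–C2H2–C3H(OTBS)–C4H(CH3); C9 on the face of the C3 oxygen, C6 on the face of the C4 methyl | O=C1C(Cl)(Cl)[C@@]2(C1)C(C)=CC[C@@H](O[Si](C)(C)C(C)(C)C)[C@@H]2C | intermediate
11 | spiro dichlorocyclopentanone: ring C5–C9Cl2–C8(=O)–C7H2–C6H2, six-membered ring and configuration as in 10 | O=C1C(Cl)(Cl)[C@@]2(CC1)C(C)=CC[C@@H](O[Si](C)(C)C(C)(C)C)[C@@H]2C | intermediate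
12 | spiro cyclopentanone: ring C5–C9H2–C8(=O)–C7H2–C6H2, otherwise as 11 | O=C1C[C@@]2(CC1)C(C)=CC[C@@H](O[Si](C)(C)C(C)(C)C)[C@@H]2C | intermediate
13 | silyl enol ether: C8(OSiMe3)=C7 enol ether of 12 | C[Si](C)(C)OC1=CC[C@]2(C1)C(C)=CC[C@@H](O[Si](C)(C)C(C)(C)C)[C@@H]2C | intermediate
14 | spiro cyclopentenone: C6=C7–C8(=O)–C9H2, otherwise as 12 | O=C1C[C@@]2(C=C1)C(C)=CC[C@@H](O[Si](C)(C)C(C)(C)C)[C@@H]2C | intermediate
15 | spiro cyclopentenol, (8R): C8–OH on the cyclopentene face that also carries C10 | O[C@@H]1C[C@@]2(C=C1)C(C)=CC[C@@H](O[Si](C)(C)C(C)(C)C)[C@@H]2C | intermediate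
16 | bromoacetyl bromide | BrCC(Br)=O | starting material
17 | C8 bromoacetate of 15 | BrCC(=O)O[C@@H]1C[C@@]2(C=C1)C(C)=CC[C@@H](O[Si](C)(C)C(C)(C)C)[C@@H]2C | intermediate
18 | C8 diazoacetate of 15 (spiro cyclopent-2-enyl diazoacetate, key-step precursor) | [N-]=[N+]=CC(=O)O[C@@H]1C[C@@]2(C=C1)C(C)=CC[C@@H](O[Si](C)(C)C(C)(C)C)[C@@H]2C | intermediate
19 | cyclopropane-fused spiro lactone (key-step product): lactone C8–O–C12(=O)–C11–C7 and cyclopropane C6–C7–C11, both on the C8-oxygen face | O=C1O[C@@H]2C[C@@]3([C@@H]4[C@H]1[C@H]24)C(C)=CC[C@@H](O[Si](C)(C)C(C)(C)C)[C@@H]3C | intermediate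
20 | cis-fused γ-lactone: C7–C11H2–C12(=O)–O–C8, C6H2; C3–OTBS, C10(CH3)=C1H–C2H2 | O=C1O[C@@H]2C[C@@]3(C[C@@H]2C1)C(C)=CC[C@@H](O[Si](C)(C)C(C)(C)C)[C@@H]3C | intermediate
21 | C2 enone: C10(CH3)=C1H–C2(=O), otherwise as 20 | O=C1O[C@@H]2C[C@@]3(C[C@@H]2C1)C(C)=CC(=O)[C@@H](O[Si](C)(C)C(C)(C)C)[C@@H]3C | intermediate
22 | C2 allylic alcohol, (2S): C2–OH trans to C3–OTBS | O=C1O[C@@H]2C[C@@]3(C[C@@H]2C1)C(C)=C[C@H](O)[C@@H](O[Si](C)(C)C(C)(C)C)[C@@H]3C | intermediate
23 | C2/C3 bis(TBS) ether of 22 | O=C1O[C@@H]2C[C@@]3(C[C@@H]2C1)C(C)=C[C@H](O[Si](C)(C)C(C)(C)C)[C@@H](O[Si](C)(C)C(C)(C)C)[C@@H]3C | intermediate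
24 | Mannich base: C11–CH2NMe2 lactone (C11 epimers) | CN(C)CC1C(=O)O[C@@H]2C[C@@]3(C[C@H]12)C(C)=C[C@H](O[Si](C)(C)C(C)(C)C)[C@@H](O[Si](C)(C)C(C)(C)C)[C@@H]3C | intermediate
25 | methiodide of 24: C11–CH2NMe3+ I− | [I-].C[N+](C)(C)CC1C(=O)O[C@@H]2C[C@@]3(C[C@H]12)C(C)=C[C@H](O[Si](C)(C)C(C)(C)C)[C@@H](O[Si](C)(C)C(C)(C)C)[C@@H]3C | intermediate
26 | α-methylene lactone: C11=C13H2, C2/C3 bis(TBS) ether, C10–CH3 | C=C1C(=O)O[C@@H]2C[C@@]3(C[C@H]12)C(C)=C[C@H](O[Si](C)(C)C(C)(C)C)[C@@H](O[Si](C)(C)C(C)(C)C)[C@@H]3C | intermediate
27 | C14 allylic alcohol: C10–CH2OH, otherwise as 26 | C=C1C(=O)O[C@@H]2C[C@@]3(C[C@H]12)C(CO)=C[C@H](O[Si](C)(C)C(C)(C)C)[C@@H](O[Si](C)(C)C(C)(C)C)[C@@H]3C | intermediate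
28 | angelic acid, (Z)-2-methylbut-2-enoic acid | C/C=C(/C)C(O)=O | starting material
29 | mixed anhydride: (Z)-2-methylbut-2-enoic 2,4,6-trichlorobenzoic anhydride | C/C=C(/C)C(=O)OC(=O)c1c(Cl)cc(Cl)cc1Cl | intermediate
30 | C14 angelate, C2/C3 bis(TBS) ether | C=C1C(=O)O[C@@H]2C[C@@]3(C[C@H]12)C(COC(=O)/C(C)=C\C)=C[C@H](O[Si](C)(C)C(C)(C)C)[C@@H](O[Si](C)(C)C(C)(C)C)[C@@H]3C | intermediate
31 | CNP0224912.1: (2S,3S,4R,5R,7R,8R) in the numbering above; C14 angelate, 2,3-trans-diol, cis-fused α-methylene-γ-lactone | C=C1C(=O)O[C@@H]2C[C@@]3(C[C@H]12)C(COC(=O)/C(C)=C\C)=C[C@H](O)[C@@H](O)[C@@H]3C | target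

**Totals.** Total step count: 21. Longest linear sequence: 21 steps (1 → 31).

**Steps most likely to fail**

Step 6. What may go wrong: poor facial selectivity in the ketene cycloaddition. The cyclohexene can place the C4 methyl axial or equatorial, and the ketene may then add to both faces of the exocyclic alkene and give both C5 epimers. The fallback sets out from dienol 6 and comes back at cyclopentanone 12; it tethers the ketene to the C3 oxygen, which lies on the face where C9 must arrive. O-Alkylation of 6 with bromoacetic acid (NaH, THF) should give alkoxyacetic acid F1, and oxalyl chloride converts it into acid chloride F2. Et3N in refluxing toluene at high dilution generates alkoxyketene F3. Its intramolecular [2+2] cycloaddition to the exocyclic alkene (ketene α-carbon to C5 through a five-membered oxolane ring, carbonyl carbon to C6) can only give tricyclic alkoxycyclobutanone F4. Diazomethane is expected to expand the four-membered ring on its unsubstituted side to bridged alkoxycyclopentanone F5. SmI2 in THF/MeOH then cleaves the C9–O bond next to the ketone and frees the C3 hydroxyl in hydroxy ketone F6, and TBSCl/imidazole returns 12.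

Step 13. What may go wrong: diversion of the carbenoid. Hydride abstraction from the allylic C8–H (which would return enone 14), C–H insertion or carbene dimerisation may outrun addition to the hindered C6 terminus next to the quaternary C5. The fallback sets out from alcohol 15 and comes back at lactone 20; it uses radical instead of carbene chemistry (Ueno–Stork cyclisation). Alcohol 15, ethyl vinyl ether and N-bromosuccinimide (CH2Cl2, −20 °C) should give bromoacetal F7. Bu3SnH/AIBN (benzene, 80 °C) generates the primary radical, which closes 5-exo onto C7 on the oxygen's face and is reduced at C6, giving cis-fused ethyl acetal F8. PPTS in wet acetone hydrolyses it to lactol F9, and Dess–Martin periodinane oxidises this to 20.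

Step 14. What may go wrong: electron transfer to the unactivated lactone carbonyl may be too slow, so that the cyclopropane survives or the reagent attacks the lactone instead. The fallback sets out from alcohol 15 and comes back at lactone 20; it places a second, removable acceptor on C11. Acylation of 15 with methyl malonyl chloride (pyridine, CH2Cl2) gives mixed malonate F10, and diazo transfer (4-acetamidobenzenesulfonyl azide, Et3N, MeCN) gives diazomalonate F11. Rh2(OAc)4 in refluxing 1,2-dichloroethane gives ester-bearing cyclopropyl lactone F12. SmI2/HMPA should open this doubly activated cyclopropane at C11–C6 (reductive opening of cyclopropane-1,1-dicarbonyl compounds) to ester lactone F13. Krapcho demethoxycarbonylation (LiCl, wet DMSO, 140 °C) then returns 20.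

**Further compounds**

F1 | step 6 | alkoxyacetic acid: {[(1R,2R)-2,4-dimethyl-3-methylidenecyclohex-4-en-1-yl]oxy}acetic acid | CC1=CC[C@@H](OCC(O)=O)[C@H](C)C1=C
F2 | step 6 | acid chloride of F1 | CC1=CC[C@@H](OCC(Cl)=O)[C@H](C)C1=C
F3 | step 6 | alkoxyketene from F2 | CC1=CC[C@@H](OC=C=O)[C@H](C)C1=C
F4 | step 6 | tricyclic alkoxycyclobutanone: C9(H) bonded to C5, to C8(=O) and to the C3 oxygen; C8 bonded to C6H2 | O=C1C[C@@]23C(C)=CC[C@@H](O[C@H]12)[C@@H]3C
F5 | step 6 | bridged alkoxycyclopentanone: ring C5–C9(O)–C8(=O)–C7H2–C6H2 with C9–O–C3 ether bridge | O=C1CC[C@@]23C(C)=CC[C@@H](O[C@H]12)[C@@H]3C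
F6 | step 6 | hydroxy ketone: 12 with free C3 hydroxyl | O=C1C[C@@]2(CC1)C(C)=CC[C@@H](O)[C@@H]2C
F7 | step 13 | bromoacetal: C8–O–CH(OEt)–CH2Br ether of 15 (acetal epimers) | CCOC(CBr)O[C@@H]1C[C@@]2(C=C1)C(C)=CC[C@@H](O[Si](C)(C)C(C)(C)C)[C@@H]2C
F8 | step 13 | cis-fused ethyl acetal: 20 with C12 as CH(OEt) (acetal epimers) | CCOC1O[C@@H]2C[C@@]3(C[C@@H]2C1)C(C)=CC[C@@H](O[Si](C)(C)C(C)(C)C)[C@@H]3C
F9 | step 13 | lactol: 20 with C12 as CH(OH) | OC1O[C@@H]2C[C@@]3(C[C@@H]2C1)C(C)=CC[C@@H](O[Si](C)(C)C(C)(C)C)[C@@H]3C
F10 | step 14 | mixed malonate: C8 methyl malonate of 15 | COC(=O)CC(=O)O[C@@H]1C[C@@]2(C=C1)C(C)=CC[C@@H](O[Si](C)(C)C(C)(C)C)[C@@H]2C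
F11 | step 14 | diazomalonate of F10 | COC(=O)C(=[N+]=[N-])C(=O)O[C@@H]1C[C@@]2(C=C1)C(C)=CC[C@@H](O[Si](C)(C)C(C)(C)C)[C@@H]2C
F12 | step 14 | ester-bearing cyclopropyl lactone: 19 with CO2CH3 in place of H on C11 | O=C1O[C@@H]2C[C@@]3([C@@H]4[C@@]1(C(=O)OC)[C@H]24)C(C)=CC[C@@H](O[Si](C)(C)C(C)(C)C)[C@@H]3C
F13 | step 14 | ester lactone: 20 with CO2CH3 on C11 (C11 epimers) | COC(=O)C1C(=O)O[C@@H]2C[C@@]3(C[C@H]12)C(C)=CC[C@@H](O[Si](C)(C)C(C)(C)C)[C@@H]3C
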